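Percent of the charge is the unit in which Friday's flask, the one asked about, and Thursday's richer run can be read side by side.

| flask | starting material | reagent in the second phase | protic impurity | remark | time | volume of the second phase over the first |
|---|---|---|---|---|---|---|
| Friday's | 0.16 M | 1.3 equiv | 0.016 M | the very flask that is asked about, followed so far |  |  |
| Thursday's | 0.24 M | 1.3 equiv | 0.016 M | run made earlier |  |  |
| flask | 0.16 M | 1.30 equiv | 0.0160 M |  | 10 h | 0.25 |

- Friday's (time / h: target / %, starting material / %): 0.200: 26.9, 66.3; 0.667: 36.8, 32.3; 1.00: 36.6, 22.7; 1.50: 39.5, 13.8; 2.50: 38.1, 8.3; 3.00: 37.5, 5.4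
- Thursday's (time / h: target / %, starting material / %): 0.667: 39.3, 25.1; 1.33: 38.9, 9.6; 2.00: 38.1, 5.6; 2.50: 38.7, 5.1; 3.00: 35.1, 3.9; 4.00: 37.3, 2.4

(scatter of a reading: 1 percentage point)

1. target at 10 h, in percent of the starting material charged
2. part of the starting material charged that has reacted at 10 h

- in the second phase: reagent in the second phase; everything else is in the first
- charges count per volume of the first phase; a concentration in a rate is the amount of a species over the volume of its own phase; every rate counts per litre of the first phase
- the earlier runs hold the two phases in the same ratio of volumes as the flask asked about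

Thursday's run is read later than Friday's, so I take two half-lives from it. Between 2.00 h and 4.00 h the readings of the starting material give a half-life of

tA = 1.64 h

Between 0.667 h and 4.00 h the target slips, and at that pace it halves in

tP = 44.2 h

I call tP the plateau half-life, the time in which the target halves at the pace read from Thursday's run. It rests on a fall of 2 percentage points against a scatter of 1 point, so it is loose. The asked 10 h is longer than tA and shorter than tP. Carrying both half-lives over from Thursday's richer run is an estimate; from Friday's last readings, 7.00 h earlier, I reckon for the asked time:

target = 37.5% × 0.5^(7.00 h / tP) = 33.6%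

starting material left = 5.4% × 0.5^(7.00 h / tA) = 0.278%, so reacted = 99.7%

The forecast gives 36.5% and 98.5%: “I expect the target to stay about 37%, perhaps drifting slightly lower”. My target is lower than the forecast's by 2.9 points.

The flask gives 33.3% and 99.5%.

    reagent in the reaction phase ⇌ reagent in the second phase, rate k1*([reagent in the reaction phase] - [reagent in the second phase]/K1) per volume of the first phase (partition coefficient = 0.453, kL = 0.00124 s⁻¹)
    starting material + reagent in the reaction phase → target (k = 0.00371 L mol⁻¹ s⁻¹)
    reagent in the reaction phase + target → over-reacted product (k = 6.32 × 10⁻⁴ L mol⁻¹ s⁻¹)
    starting material + protic impurity → quenched substrate (k = 0.00251 L mol⁻¹ s⁻¹)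
    target ⇌ isomer of the product (K = 0.928, k = 5.42 × 10⁻⁴ s⁻¹)

The flask's target stands 0.30 points from my reckoning, and the forecast's stands 3.2 points from it. The neighbour is this same flask read at 2.5 h. Between that reading and 10 h the target falls at a pace that corresponds to a half-life of 39.4 h, against a tP of 44.2 h. Run back from Friday's last reading, tP gives 37.8% for the neighbour, which holds 38.0% of target.

(Readings and results were generated by integration on assumed constants; the scatter is artificial.)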